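Labdane numbering is used. Ring B of the cis-fused decalin is a methylenecyclohexane, so its C7–C8(=C17)–C9 unit is a trimethylenemethane piece and ring B is cut at C6–C7 and C9–C10, a (3+3) disconnection. In one flask, ring A enone bromide 10 (C6 as CH2Br, C10 as enone β-carbon) and 2-(silylmethyl)allyl acetate 19 are joined: nickel-catalysed allyl–alkyl coupling makes C6–C7 and leaves an allylsilane that, with EtAlCl2, adds to the enone to make C9–C10. This closes ring B and sets the quaternary C10, the cis fusion, C9 and the exocyclic methylene at once.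

Key step: step 11

Assumption 1: the SMILES is read as the A/B cis-fused diastereomer (H-5 and the C-10 methyl on the same face; 1S,4aR,5S,8aS), and the route is built for exactly that isomer.
Assumption 2: the catalyst in step 3 is taken to follow the formyl C–H···O binding model; whichever catalyst antipode delivers the drawn enantiomer is used.

Step 1
Reactants: 1 glyoxal (40 % aqueous); 2 methyl 2-(triphenyl-λ5-phosphanylidene)propanoate
Product: 3 methyl (E)-2-methyl-4-oxobut-2-enoate
Conditions: 1 (5 equiv), CH2Cl2/H2O, 0 °C → rt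
Reagents that add atoms: none
Why: Wittig olefination with a stabilised α-methyl ylide should be E-selective (CHO trans to CO2Me), and the excess of glyoxal should hold it at mono-olefination.

Step 2
Reactants: 4 (E)-pent-3-en-2-one
Product: 6 tert-butyl(dimethyl)[(E)-penta-1,3-dien-2-yloxy]silane, via lithium dienolate 5 (not isolated)
Conditions: LiN(iPr)2, THF, −78 °C; then TBSCl, HMPA, −78 °C → 0 °C
Reagents that add atoms: tert-butyldimethylsilyl chloride, CC(C)(C)[Si](C)(C)Cl
Why: Kinetic deprotonation of the methyl ketone side and O-silylation (silyl enol ether formation) should give the 2-silyloxy-1,3-diene and not the linear dienol ether.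

Step 3
Reactants: 3 methyl (E)-2-methyl-4-oxobut-2-enoate; 6 tert-butyl(dimethyl)[(E)-penta-1,3-dien-2-yloxy]silane
Product: 7 methyl (1S,5S,6S)-3-[(tert-butyldimethylsilyl)oxy]-6-formyl-1,5-dimethylcyclohex-3-ene-1-carboxylate
Conditions: 3,3-diphenyl-1-(o-tolyl)tetrahydro-1H,3H-pyrrolo[1,2-c][1,3,2]oxazaborole (20 mol %, enantiomer giving the 1S,5S,6S adduct), HN(SO2CF3)2 (18 mol %), CH2Cl2, −78 °C → −40 °C
Reagents that add atoms: none
Why: Catalytic asymmetric Diels–Alder reaction in which the boron-bound formyl group makes the ester-bearing carbon the electrophilic terminus (the CH2 end of the diene forms quaternary C4), suprafacial addition carries the E geometry into the trans CHO/CO2Me relation at C4/C5, the chiral oxazaborolidinium shields one enal face to fix the absolute configuration, and the endo-formed C10 centre is erased in step 5.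

Step 4
Reactants: 7 methyl (1S,5S,6S)-3-[(tert-butyldimethylsilyl)oxy]-6-formyl-1,5-dimethylcyclohex-3-ene-1-carboxylate
Product: 8 methyl (1S,5R,6S)-3-[(tert-butyldimethylsilyl)oxy]-6-(hydroxymethyl)-1,5-dimethylcyclohex-3-ene-1-carboxylate
Conditions: NaBH4, THF/EtOH, −20 °C
Reagents that add atoms: none
Why: Chemoselective borohydride reduction of the aldehyde beside the hindered ester and the silyl enol ether; it removes the acidic formyl α-hydrogen at C5 before the enone is made, so C5 cannot epimerise.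

Step 5
Reactants: 8 methyl (1S,5R,6S)-3-[(tert-butyldimethylsilyl)oxy]-6-(hydroxymethyl)-1,5-dimethylcyclohex-3-ene-1-carboxylate
Product: 9 methyl (1S,2S)-2-(hydroxymethyl)-1,3-dimethyl-5-oxocyclohex-3-ene-1-carboxylate
Conditions: Pd(OAc)2 (1.1 equiv), MeCN, rt
Reagents that add atoms: none
Why: Saegusa–Ito oxidation, in which the palladium enolate formed at C1 can only lose the C10 hydrogen, so the 3-methyl enone should form regiospecifically with C4 and C5 untouched.

Step 6
Reactants: 9 methyl (1S,2S)-2-(hydroxymethyl)-1,3-dimethyl-5-oxocyclohex-3-ene-1-carboxylate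
Product: 10 methyl (1S,2S)-2-(bromomethyl)-1,3-dimethyl-5-oxocyclohex-3-ene-1-carboxylate
Conditions: CBr4, PPh3, CH2Cl2, 0 °C
Reagents that add atoms: carbon tetrabromide, BrC(Br)(Br)Br
Why: Appel bromination of the primary alcohol under neutral conditions, chosen because an amine base could trigger vinylogous loss of HBr.

Step 7
Reactants: 11 but-2-yne-1,4-diol; 12 [2-(1,3-dioxolan-2-yl)ethyl]magnesium bromide
Product: 13 (E)-2-[2-(1,3-dioxolan-2-yl)ethyl]but-2-ene-1,4-diol
Conditions: 12 (4 equiv), CuBr·SMe2 (10 mol %), THF, 0 °C → 35 °C; aq. NH4Cl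
Reagents that add atoms: none
Why: Copper-catalysed anti-carbomagnesiation of the propargylic dialkoxide, in which the chelated vinylmagnesium intermediate places the new alkyl group trans to magnesium, which after protonation is the E geometry of the side chain (the two CH2OH groups trans).

Step 8
Reactants: 13 (E)-2-[2-(1,3-dioxolan-2-yl)ethyl]but-2-ene-1,4-diol
Product: 14 2-{(3E)-5-[(tert-butyldiphenylsilyl)oxy]-3-{[(tert-butyldiphenylsilyl)oxy]methyl}pent-3-en-1-yl}-1,3-dioxolane
Conditions: TBDPSCl, imidazole, DMF, rt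
Reagents that add atoms: tert-butyl(chloro)diphenylsilane, CC(C)(C)[Si](Cl)(c1ccccc1)c1ccccc1
Why: Standard silylation of both primary allylic alcohols; the TBDPS group is chosen to survive aqueous acid and EtAlCl2.

Step 9
Reactants: 14 2-{(3E)-5-[(tert-butyldiphenylsilyl)oxy]-3-{[(tert-butyldiphenylsilyl)oxy]methyl}pent-3-en-1-yl}-1,3-dioxolane
Product: 15 (4E)-6-[(tert-butyldiphenylsilyl)oxy]-4-{[(tert-butyldiphenylsilyl)oxy]methyl}hex-4-enal
Conditions: 1 M HCl, THF, 40 °C
Reagents that add atoms: water, O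
Why: Acid hydrolysis of the dioxolane (acetal cleavage), to which TBDPS ethers are stable.

Step 10
Reactants: 15 (4E)-6-[(tert-butyldiphenylsilyl)oxy]-4-{[(tert-butyldiphenylsilyl)oxy]methyl}hex-4-enal; 16 (2-bromoprop-2-en-1-yl)trimethylsilane
Product: 19 (6E)-8-[(tert-butyldiphenylsilyl)oxy]-6-{[(tert-butyldiphenylsilyl)oxy]methyl}-2-[(trimethylsilyl)methyl]octa-1,6-dien-3-yl acetate (racemic at C-3), via vinylmagnesium bromide 17 (not isolated), via magnesium alkoxide 18 (not isolated)
Conditions: 16, Mg turnings, THF, 50 °C; then 15, −78 °C; then Ac2O, DMAP (cat.), −78 °C → 0 °C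
Reagents that add atoms: acetic anhydride, CC(=O)OC(C)=O
Why: Grignard addition to the aldehyde followed by O-acetylation in the same flask; the carbinol centre is formed racemic, which is harmless because it becomes an allyl terminus in step 11.

Step 11
Reactants: 10 methyl (1S,2S)-2-(bromomethyl)-1,3-dimethyl-5-oxocyclohex-3-ene-1-carboxylate; 19 (6E)-8-[(tert-butyldiphenylsilyl)oxy]-6-{[(tert-butyldiphenylsilyl)oxy]methyl}-2-[(trimethylsilyl)methyl]octa-1,6-dien-3-yl acetate
Product: 21 methyl (1S,4aR,5S,8aS)-5-{(3E)-5-[(tert-butyldiphenylsilyl)oxy]-3-{[(tert-butyldiphenylsilyl)oxy]methyl}pent-3-en-1-yl}-1,4a-dimethyl-6-methylidene-3-oxodecahydronaphthalene-1-carboxylate, via allylsilane enone 20 (not isolated)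
Conditions: NiCl2(dme) (10 mol %), 4,4′,4″-tri-tert-butyl-2,2′:6′,2″-terpyridine (10 mol %), Zn dust, THF (5 vol % DMA), 40 °C; then solvent exchange to CH2Cl2, EtAlCl2 (5 equiv), −78 °C → −20 °C; aq. NaHCO3
Reagents that add atoms: none
Why: Zerovalent nickel (from NiCl2(dme) and Zn) ionises the branched acetate to a 2-(silylmethyl)allylnickel species, captures the alkyl radical from bromide 10 and eliminates at the unsubstituted terminus, forming C6–C7 with the C9 substituent syn, that is cis to CH2SiMe3 (known type: nickel-catalysed reductive allyl–alkyl cross-electrophile coupling, which gives linear products from branched acetates). EtAlCl2 then activates the enone and the allylsilane attacks C10 through C9 in an anti SE2′ sense with loss of Me3Si, forming C9–C10 and moving the double bond to C8=C17 (known type: intramolecular Hosomi–Sakurai conjugate addition to a 4-tethered 3-methylcyclohexenone). Ring B closes as a 6-exo-trig conjugate addition onto the enone, with the allylsilane double bond inside the forming ring. C10 is controlled by C5, because the three-atom tether reaches only the enone face syn to C6 (axial attack, tether pseudo-equatorial), which gives the cis fusion; C9 is controlled by the allylsilane geometry, because in the chair-like transition state C11 (trans to C7 on the alkene) sits equatorial and ends cis to the C10 methyl. The step needs attack through C9 and not C17, which the Lewis-acid SE2′ mechanism secures, and the chair over the boat arrangement, which is secured by the 1,3-diaxial clash that an axial C11 would suffer with quaternary C4.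

Step 12
Reactants: 21 methyl (1S,4aR,5S,8aS)-5-{(3E)-5-[(tert-butyldiphenylsilyl)oxy]-3-{[(tert-butyldiphenylsilyl)oxy]methyl}pent-3-en-1-yl}-1,4a-dimethyl-6-methylidene-3-oxodecahydronaphthalene-1-carboxylate
Product: 23 methyl (1S,4aR,5S,8aS)-5-{(3E)-5-[(tert-butyldiphenylsilyl)oxy]-3-{[(tert-butyldiphenylsilyl)oxy]methyl}pent-3-en-1-yl}-1,4a-dimethyl-6-methylidenedecahydronaphthalene-1-carboxylate, via tosylhydrazone 22 (not isolated)
Conditions: TsNHNH2, EtOH, 60 °C; evaporate; catecholborane, CHCl3, 0 °C; then NaOAc·3H2O, 60 °C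
Reagents that add atoms: none
Why: Tosylhydrazone formation and catecholborane reduction (a mild Wolff–Kishner equivalent) should turn the unhindered C=O into CH2 with loss of N2, under conditions that leave the ester, the silyl ethers and both alkenes alone.

Step 13
Reactants: 23 methyl (1S,4aR,5S,8aS)-5-{(3E)-5-[(tert-butyldiphenylsilyl)oxy]-3-{[(tert-butyldiphenylsilyl)oxy]methyl}pent-3-en-1-yl}-1,4a-dimethyl-6-methylidenedecahydronaphthalene-1-carboxylate
Product: 24 methyl (1S,4aR,5S,8aS)-5-[(3E)-5-hydroxy-3-(hydroxymethyl)pent-3-en-1-yl]-1,4a-dimethyl-6-methylidenedecahydronaphthalene-1-carboxylate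
Conditions: Bu4NF, AcOH (1 equiv), THF, rt
Reagents that add atoms: none
Why: Fluoride cleavage of both silyl ethers (desilylation); the buffered medium should spare the hindered methyl ester.

Compound list
1 | glyoxal | O=CC=O | starting material
2 | methyl 2-(triphenyl-λ5-phosphanylidene)propanoate | COC(=O)C(C)=P(c1ccccc1)(c1ccccc1)c1ccccc1 | starting material
3 | methyl (E)-2-methyl-4-oxobut-2-enoate | O=C/C=C(\C)C(=O)OC | intermediate
4 | (E)-pent-3-en-2-one | C/C=C/C(C)=O | starting material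
5 | lithium (E)-penta-1,3-dien-2-olate | C/C=C/C(=C)O[Li] | intermediate
6 | tert-butyl(dimethyl)[(E)-penta-1,3-dien-2-yloxy]silane | C/C=C/C(=C)O[Si](C)(C)C(C)(C)C | intermediate
7 | methyl (1S,5S,6S)-3-[(tert-butyldimethylsilyl)oxy]-6-formyl-1,5-dimethylcyclohex-3-ene-1-carboxylate (CHO trans to CO2Me; 5-methyl cis to CHO) | O=C[C@H]1[C@@H](C)C=C(O[Si](C)(C)C(C)(C)C)C[C@]1(C)C(=O)OC | intermediate
8 | methyl (1S,5R,6S)-3-[(tert-butyldimethylsilyl)oxy]-6-(hydroxymethyl)-1,5-dimethylcyclohex-3-ene-1-carboxylate | OC[C@H]1[C@@H](C)C=C(O[Si](C)(C)C(C)(C)C)C[C@]1(C)C(=O)OC | intermediate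
9 | methyl (1S,2S)-2-(hydroxymethyl)-1,3-dimethyl-5-oxocyclohex-3-ene-1-carboxylate (CH2OH trans to CO2Me) | O=C1C=C(C)[C@H](CO)[C@@](C)(C(=O)OC)C1 | intermediate
10 | methyl (1S,2S)-2-(bromomethyl)-1,3-dimethyl-5-oxocyclohex-3-ene-1-carboxylate | O=C1C=C(C)[C@H](CBr)[C@@](C)(C(=O)OC)C1 | intermediate
11 | but-2-yne-1,4-diol | OCC#CCO | starting material
12 | [2-(1,3-dioxolan-2-yl)ethyl]magnesium bromide (THF solution) | Br[Mg]CCC1OCCO1 | starting material
13 | (E)-2-[2-(1,3-dioxolan-2-yl)ethyl]but-2-ene-1,4-diol | OC/C=C(/CO)CCC1OCCO1 | intermediate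
14 | 2-{(3E)-5-[(tert-butyldiphenylsilyl)oxy]-3-{[(tert-butyldiphenylsilyl)oxy]methyl}pent-3-en-1-yl}-1,3-dioxolane | CC(C)(C)[Si](c1ccccc1)(c1ccccc1)OC/C=C(/CO[Si](c1ccccc1)(c1ccccc1)C(C)(C)C)CCC1OCCO1 | intermediate
15 | (4E)-6-[(tert-butyldiphenylsilyl)oxy]-4-{[(tert-butyldiphenylsilyl)oxy]methyl}hex-4-enal | O=CCC/C(=C\CO[Si](c1ccccc1)(c1ccccc1)C(C)(C)C)CO[Si](c1ccccc1)(c1ccccc1)C(C)(C)C | intermediate
16 | (2-bromoprop-2-en-1-yl)trimethylsilane | C=C(Br)C[Si](C)(C)C | starting material
17 | {3-(trimethylsilyl)prop-1-en-2-yl}magnesium bromide | C=C([Mg]Br)C[Si](C)(C)C | intermediate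
18 | bromomagnesium alkoxide of (6E)-8-[(tert-butyldiphenylsilyl)oxy]-6-{[(tert-butyldiphenylsilyl)oxy]methyl}-2-[(trimethylsilyl)methyl]octa-1,6-dien-3-ol (racemic) | C=C(C[Si](C)(C)C)C(O[Mg]Br)CC/C(=C\CO[Si](c1ccccc1)(c1ccccc1)C(C)(C)C)CO[Si](c1ccccc1)(c1ccccc1)C(C)(C)C | intermediate
19 | (6E)-8-[(tert-butyldiphenylsilyl)oxy]-6-{[(tert-butyldiphenylsilyl)oxy]methyl}-2-[(trimethylsilyl)methyl]octa-1,6-dien-3-yl acetate (racemic at C-3) | C=C(C[Si](C)(C)C)C(OC(C)=O)CC/C(=C\CO[Si](c1ccccc1)(c1ccccc1)C(C)(C)C)CO[Si](c1ccccc1)(c1ccccc1)C(C)(C)C | intermediate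
20 | methyl (1S,2S)-2-{(3Z,7E)-9-[(tert-butyldiphenylsilyl)oxy]-7-{[(tert-butyldiphenylsilyl)oxy]methyl}-3-[(trimethylsilyl)methyl]nona-3,7-dien-1-yl}-1,3-dimethyl-5-oxocyclohex-3-ene-1-carboxylate | O=C1C=C(C)[C@H](CC/C(C[Si](C)(C)C)=C/CC/C(=C\CO[Si](c2ccccc2)(c2ccccc2)C(C)(C)C)CO[Si](c2ccccc2)(c2ccccc2)C(C)(C)C)[C@@](C)(C(=O)OC)C1 | intermediate
21 | methyl (1S,4aR,5S,8aS)-5-{(3E)-5-[(tert-butyldiphenylsilyl)oxy]-3-{[(tert-butyldiphenylsilyl)oxy]methyl}pent-3-en-1-yl}-1,4a-dimethyl-6-methylidene-3-oxodecahydronaphthalene-1-carboxylate (cis-fused) | C=C1CC[C@H]2[C@](C)(CC(=O)C[C@]2(C)C(=O)OC)[C@H]1CC/C(=C\CO[Si](c3ccccc3)(c3ccccc3)C(C)(C)C)CO[Si](c3ccccc3)(c3ccccc3)C(C)(C)C | intermediate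
22 | 4-methylbenzenesulfonylhydrazone of 21 at C-3 | C=C1CC[C@H]2[C@](C)(CC(=NNS(=O)(=O)c3ccc(C)cc3)C[C@]2(C)C(=O)OC)[C@H]1CC/C(=C\CO[Si](c3ccccc3)(c3ccccc3)C(C)(C)C)CO[Si](c3ccccc3)(c3ccccc3)C(C)(C)C | intermediate
23 | methyl (1S,4aR,5S,8aS)-5-{(3E)-5-[(tert-butyldiphenylsilyl)oxy]-3-{[(tert-butyldiphenylsilyl)oxy]methyl}pent-3-en-1-yl}-1,4a-dimethyl-6-methylidenedecahydronaphthalene-1-carboxylate | C=C1CC[C@H]2[C@](C)(CCC[C@]2(C)C(=O)OC)[C@H]1CC/C(=C\CO[Si](c3ccccc3)(c3ccccc3)C(C)(C)C)CO[Si](c3ccccc3)(c3ccccc3)C(C)(C)C | intermediate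
24 | methyl (1S,4aR,5S,8aS)-5-[(3E)-5-hydroxy-3-(hydroxymethyl)pent-3-en-1-yl]-1,4a-dimethyl-6-methylidenedecahydronaphthalene-1-carboxylate | C=C1CC[C@H]2[C@](C)(CCC[C@]2(C)C(=O)OC)[C@H]1CC/C(=C\CO)CO | target

Total step count: 13. Longest linear sequence: 8 steps (1, 3, 4, 5, 6, 11, 12, 13).

Steps most likely to fail

Step 11. The C6 radical may close a three-membered ring onto the enone or be reduced before nickel captures it. The allylsilane geometry may scramble at nickel and erode selectivity at C9, and the silane may be lost by protonation before cyclisation. The fallback sets out from aldehyde 15 and bromide 10 and returns at 21. Horner–Wadsworth–Emmons olefination of 15 with ethyl 2-(diethoxyphosphoryl)-3-(trimethylsilyl)propanoate (NaH, THF) should give the silylmethyl enoate F1 with the C9 substituent trans to the ester. Reduction with iBu2AlH gives the allylic alcohol F2, and MsCl/LiCl/2,4,6-collidine in DMF gives the primary allylic chloride F3 of fixed geometry. Bromide 10 is turned into the alkylzinc bromide F4 (Zn, LiCl, THF) and coupled with F3 by nickel-catalysed Negishi allyl–alkyl coupling (NiCl2(dme), 2,2′-bipyridine), a polar transmetalation that avoids a free C6 radical. EtAlCl2 is added after solvent exchange as before, giving 21 via 20.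

Step 3. The β,β-disubstituted enal may add too slowly, the silyl enol ether may attack the formyl group in a Mukaiyama aldol sense, or facial control may be poor. The fallback sets out from ylide 2 and diene 6 and returns at alcohol 8, bypassing 3 and 7. Wittig reaction of 2 with glyoxylic acid gives (E)-4-methoxy-3-methyl-4-oxobut-2-enoic acid F5. Acylation of lithiated (S)-4-benzyloxazolidin-2-one through the pivalic mixed anhydride gives the imide F6 (the auxiliary antipode is taken if the chelate model demands it). The Et2AlCl-promoted, auxiliary-controlled Diels–Alder reaction with 6 gives the cycloadduct F7, in which the chelated imide directs regiochemistry as the formyl group did. LiBH4 reduces the imide selectively to 8.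

Step 7. Addition of the functionalised alkyl Grignard reagent to the poorly soluble dialkoxide may be sluggish while the reagent decays thermally. The fallback sets out from 11 and returns at 14. Trans-hydroalumination with NaAlH2(OCH2CH2OMe)2 and iodinolysis give (Z)-2-iodobut-2-ene-1,4-diol F8. Silylation gives the bis-silyl vinyl iodide F9. Suzuki–Miyaura coupling of F9 with the alkylborane F10, made from 2-vinyl-1,3-dioxolane and 9-BBN (PdCl2(dppf), Cs2CO3, DMF/THF/H2O), proceeds with retention and gives 14.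

Further compounds
F1 | step 11 | ethyl (2Z,6E)-8-[(tert-butyldiphenylsilyl)oxy]-6-{[(tert-butyldiphenylsilyl)oxy]methyl}-2-[(trimethylsilyl)methyl]octa-2,6-dienoate | CCOC(=O)/C(C[Si](C)(C)C)=C/CC/C(=C\CO[Si](c1ccccc1)(c1ccccc1)C(C)(C)C)CO[Si](c1ccccc1)(c1ccccc1)C(C)(C)C
F2 | step 11 | (2Z,6E)-8-[(tert-butyldiphenylsilyl)oxy]-6-{[(tert-butyldiphenylsilyl)oxy]methyl}-2-[(trimethylsilyl)methyl]octa-2,6-dien-1-ol | OC/C(C[Si](C)(C)C)=C/CC/C(=C\CO[Si](c1ccccc1)(c1ccccc1)C(C)(C)C)CO[Si](c1ccccc1)(c1ccccc1)C(C)(C)C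
F3 | step 11 | (2E,6E)-1-chloro-2-[(trimethylsilyl)methyl]octa-2,6-diene bearing 8-OTBDPS and 6-CH2OTBDPS (C-4 chain trans to CH2Cl) | ClC/C(C[Si](C)(C)C)=C/CC/C(=C\CO[Si](c1ccccc1)(c1ccccc1)C(C)(C)C)CO[Si](c1ccccc1)(c1ccccc1)C(C)(C)C
F4 | step 11 | {[(1S,6S)-6-(methoxycarbonyl)-2,6-dimethyl-4-oxocyclohex-2-en-1-yl]methyl}zinc bromide | O=C1C=C(C)[C@H](C[Zn]Br)[C@@](C)(C(=O)OC)C1
F5 | step 3 | (E)-4-methoxy-3-methyl-4-oxobut-2-enoic acid | OC(=O)/C=C(\C)C(=O)OC
F6 | step 3 | methyl (E)-4-[(4S)-4-benzyl-2-oxooxazolidin-3-yl]-2-methyl-4-oxobut-2-enoate | COC(=O)/C(C)=C/C(=O)N1[C@@H](Cc2ccccc2)COC1=O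
F7 | step 3 | methyl (1S,5S,6S)-6-{[(4S)-4-benzyl-2-oxooxazolidin-3-yl]carbonyl}-3-[(tert-butyldimethylsilyl)oxy]-1,5-dimethylcyclohex-3-ene-1-carboxylate | O=C([C@H]1[C@@H](C)C=C(O[Si](C)(C)C(C)(C)C)C[C@]1(C)C(=O)OC)N1[C@@H](Cc2ccccc2)COC1=O
F8 | step 7 | (Z)-2-iodobut-2-ene-1,4-diol | OC/C=C(\I)CO
F9 | step 7 | (Z)-1,4-bis[(tert-butyldiphenylsilyl)oxy]-2-iodobut-2-ene | CC(C)(C)[Si](c1ccccc1)(c1ccccc1)OC/C=C(\I)CO[Si](c1ccccc1)(c1ccccc1)C(C)(C)C
F10 | step 7 | 9-[2-(1,3-dioxolan-2-yl)ethyl]-9-borabicyclo[3.3.1]nonane | C1CC2CCCC(C1)B2CCC1OCCO1
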